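## The problem

The target is a heliangolide-type germacranolide: a ten-membered carbocycle C1–C10 (germacrane numbering throughout; C14 on C10, C15 on C4, C11–C13 on C7) with a Z-C4=C5 alkene, a trans 1,10-epoxide and an α-methylene-γ-lactone (C12–O–C6, C11=C13) fused trans across C6–C7. C3 carries a benzoate and C8 a (2S,3S)-epoxyangelate. A synthesis must close a heavily substituted medium ring and set six ring stereocentres (C1, C3, C6, C7, C8, C10) plus the two of the side-chain acid, with no small fused carbocycle to relay stereochemistry. The centres are not independent. C6 and C7 are vicinal and can be made together in an open chain. C1 sits next to the quaternary C10, so it can steer C10 formation and then become the second epoxide carbon by inversion; the C10 hydroxyl can deliver hydride to C8; only C3, 1,3 to C1, lacks a strong internal control element. The fragile groups are the α-methylene lactone (base, nucleophiles), the 1,10-epoxide (acid, transannular attack by C4=C5), two different esters that must not migrate, and C7 whenever C8 is a ketone (α to the carbonyl and allylic to C11=C13). The feature that opens the structure is C10: a fully substituted, methyl- and oxygen-bearing carbon β to the oxygenated C8. The array C8–C9–C10 is therefore an aldol retron, a C8 ketone enolate at C9 adding to a C10 methyl ketone, with the C1 oxygen α to that ketone available for facial control. Because the open chain then holds two methyl-ketone-type carbonyls, the enolate must be generated regiospecifically, which points to an α-bromo ketone and SmI2.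

## Retrosynthesis

**Lactone last (40 ⇒ 39).** The acyl C12–O6 bond is cut and C12 lowered to the alcohol, giving epoxy diol 39. The α-methylene lactone is the least tolerant group, so it is formed in the final step by neutral oxidative lactonisation. An earlier lactone would also make C7–H doubly activated during the ketone stage. The forward step must oxidise the primary allylic C12–OH in the presence of the secondary C6–OH, the epoxide and both esters.

**Epoxide by displacement (39 ⇒ 38 ⇒ 36 ⇒ 35).** The C1–O bond of the epoxide is cut: the tertiary C10 alkoxide displaces a C1 mesylate (37) with inversion. Epoxidation of a C1=C10 alkene is the neighbouring option, but it would leave the face to the macrocycle conformation and would remove the C10 oxygen on which the key step depends. The route instead needs the (1S,10R) diol relationship and a C1 hydroxyl that can be freed alone. The silyl groups are therefore graded: triethylsilyl at C1, tert-butyldimethylsilyl at C6, tert-butyldiphenylsilyl at C12.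

**C8 ester (35 ⇒ 29 + 33).** The acyl–O8 bond is cut. Acid 33 is made separately from angelic acid 30 via alcohol 31 and epoxy alcohol 32, since epoxidation of an attached angelate could not be made selective beside the ring alkenes. Acylating C8 before C1 is unmasked means C1–OH is the only secondary hydroxyl present at the mesylation.

**C8 carbinol (29 ⇒ 28).** The C8–H bond is cut back to the ketone. The 8R/10R pair is a 1,3-anti diol, which is the outcome of intramolecular hydride delivery from a boron-bound C10 hydroxyl.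

**Ring closure at C9–C10 (28 ⇒ 26).** This is the key cut. It removes the ring, the quaternary centre and the most hindered ring bond together, and leaves an open chain whose every stereocentre except C10 and C8 is already in place. The forward step needs a regiospecific C9 enolate (samarium enolate 27 from the bromide), Felkin–Anh addition to the C10 ketone anti to the C1 silyloxy group, and cyclisation that outruns intermolecular reaction.

**Bromo ketone and benzoate (26 ⇒ 25 ⇒ 24).** The C9–Br bond is traced to silyl enol ether 25, so that C9 is marked as the nucleophilic carbon before a second ketone enters the molecule. The C3 benzoate of the target is put on directly after C3 is formed; it then serves as the protecting group and saves a protection/deprotection pair, since no organometallic step follows.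

**Fragment union at C3–C4 (24 ⇒ 23 + 4).** Cutting C3–C4 divides the chain into halves of similar size and keeps the Z-alkene intact as a Z-iodoalkene. A Nozaki–Hiyama–Kishi coupling is chosen over an alkenyllithium addition because it tolerates the C10 ketone of 4 and the enol ether of 23. The forward step should give the 1,3-anti (3S) alcohol.

**C10–C3 piece (4 ⇒ 3 ⇒ 2 ⇒ 1).** Keto aldehyde 4 comes from lactone 1 by silylation, mono-addition of MeLi and oxidation. The stereocentre of 1 becomes C1, and its descriptor (S) is the one needed before inversion.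

**C4–C9 piece (23 ⇒ 21 ⇒ 20 ⇒ 19 ⇒ 18 ⇒ 12 + 16).** The C6–C7 bond is an aldol bond with a syn relationship between the C6 oxygen and the C7 branch, so a boron aldol of imide 12 with Z-iodo enal 16 sets both centres in one step. The acyl group is then taken through Weinreb amide 19, silyl ether 20 and methyl ketone 21 to the kinetic enol ether 23 (via enolate 22), while only one ketone exists.

**Small building blocks (12 ⇒ 9 + 10; 9 ⇒ 7 ⇒ 6 ⇒ 5; 16 ⇒ 15 ⇒ 13).** Acid 9 is cut at C7–C8 to allylic chloride 7 (Grignard 8 and CO2), which comes from diol 5 via mono-silyl ether 6. The unit is symmetrical, so no regiochemistry arises. Enal 16 is the oxidation product of iodo alcohol 15, made by trans-hydroalumination/iodination of butynol 13 via alanate 14.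

## Roads not taken

**Alternative 1:** The cut is at C5–C6 together with the lactone C–O bond. Open-chain Z-iodoalkene aldehyde ester A1 is treated with CrCl2 and catalytic NiCl2; the alkenylchromium species adds to the C6 aldehyde and the chromium alkoxide closes the γ-lactone, giving A2. Its merits are real. The Ni/Cr macrocyclisation onto an aldehyde is better precedented for medium rings than a Reformatsky onto a ketone, two rings form in one flask, and the precursor needs fewer protecting groups because C1/C10 are still an alkene. Its weak points lie after the ring closure. C6 is created in the macrocyclisation and relies on C7 and ring conformation. The C1=C10 alkene must then be epoxidised on the correct face and in preference to C4=C5. C13 has to be introduced through a lactone enolate with strong base. Both acylations follow. In fairness this road is probably shorter and its ring-closing step carries less risk. The chosen plan sets against it that C1, C6, C7 and C10 are fixed by open-chain or local stereocontrol (chiral pool, auxiliary aldol, Felkin–Anh) and not by the face of a flexible ring, and that no enolate chemistry is needed on the finished lactone.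

**Alternative 2:** The cut is at C6–C7 of the bare skeleton. A germacrene A synthase-type enzyme ionises (2Z,6E)-farnesyl diphosphate A3, the distal alkene captures the allyl cation and proton loss gives the hydrocarbon A4. No chemical route can match this for the skeleton: one step, both alkene geometries and C7 set by the enzyme. The weakness is everything that follows. A4 carries no oxygen, and the target needs oxidation at C1/C10, C3, C6, C8 and C12, each site- and stereoselective, on a volatile triene prone to thermal Cope rearrangement. Each oxidation would need its own enzyme or a selective reagent, and none of this follows from A4 itself. The chosen plan is far longer to the ring, but every oxygen arrives from a defined precursor with a defined configuration.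

**Alternative 3:** The cut is at C8–C9, made by ring expansion. The potassium alkoxide of a six-membered 3-hydroxy-1,5-diene from the monoterpene chiral pool undergoes an anionic oxy-Cope shift, cleaving one ring bond and forming C8–C9, to give dienone A5 after protonation. This is attractive because the closure is unimolecular and sigmatropic: it needs no dilution, sets both ring alkene geometries through an ordered transition state and carries C3 and the C8 silyl group through. Its weakness for this target is what A5 lacks. C7 is a methylene that must still receive C11–C13 with stereocontrol next to a ketone, C6 must be reduced, the silane oxidised to the C8 hydroxyl beside two alkenes, and the epoxide and lactone built late. The ring closure itself is more secure than the chosen one. The chosen plan sets against this that C6, C7, the C11–C13 unit and the C10 oxygen are all in place when the ring closes.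

Key step: step 18

Assumption: lactone 1 is bought; it is the commercial building block derived from (S)-malic acid by reduction of the distal carboxyl group and lactonisation, so the malic acid stereocentre becomes C1.
Remark: 3 and 24 are γ-hydroxy ketones in equilibrium with five-membered hemiketals; they are drawn and named in the open form, which is the form that reacts. TESO, TBSO and TBDPSO stand for triethylsilyloxy, tert-butyldimethylsilyloxy and tert-butyldiphenylsilyloxy; ring compounds are named as germacranes.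

Step 1
Reactants: 1 (3S)-3-hydroxyoxolan-2-one
Product: 2 (3S)-3-(TESO)oxolan-2-one
Conditions: Et3SiCl, imidazole, DMF, 0 °C → rt
Reagents that add atoms: triethylsilyl chloride, CC[Si](Cl)(CC)CC
Why: Imidazole-promoted silyl ether formation on a secondary alcohol; the stereocentre is untouched, and triethylsilyl is non-chelating for step 18 yet the most labile silyl group for step 24.

Step 2
Reactants: 2 (3S)-3-(TESO)oxolan-2-one
Product: 3 (3S)-5-hydroxy-3-(TESO)pentan-2-one
Conditions: MeLi (1.05 equiv), THF, −78 °C; then H2O/pH 7 buffer at −78 °C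
Reagents that add atoms: methyllithium, [Li]C
Why: Mono-addition of an organolithium to a γ-lactone; the tetrahedral lithium hemiketal is stable at −78 °C, so a second addition should be suppressed and the methyl ketone (C10, C14) appears only on work-up.

Step 3
Reactants: 3 (3S)-5-hydroxy-3-(TESO)pentan-2-one
Product: 4 (3S)-4-oxo-3-(TESO)pentanal
Conditions: Dess–Martin periodinane, NaHCO3, CH2Cl2, 0 °C → rt
Reagents that add atoms: none
Why: Dess–Martin oxidation of the primary alcohol of the open-chain tautomer; the buffered, amine-free medium should avoid β-elimination of the silyloxy group and epimerisation at C1.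

Step 4
Reactants: 5 2-methylidenepropane-1,3-diol
Product: 6 2-(TBDPSO-methyl)prop-2-en-1-ol
Conditions: NaH (1.0 equiv), THF, 0 °C; then t-BuPh2SiCl, 0 °C → rt
Reagents that add atoms: tert-butyl(chloro)diphenylsilane, CC(C)(C)[Si](Cl)(c1ccccc1)c1ccccc1
Why: Monosilylation of a symmetrical diol through its monosodium alkoxide, a standard way to desymmetrise such diols.

Step 5
Reactants: 6 2-(TBDPSO-methyl)prop-2-en-1-ol
Product: 7 tert-butyl{[2-(chloromethyl)prop-2-en-1-yl]oxy}diphenylsilane
Conditions: N-chlorosuccinimide, PPh3, CH2Cl2, 0 °C → rt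
Reagents that add atoms: N-chlorosuccinimide, O=C1CCC(=O)N1Cl
Why: Appel-type chlorination of an allylic alcohol under neutral conditions; direct and allylic substitution give the same product.

Step 6
Reactants: 7 tert-butyl{[2-(chloromethyl)prop-2-en-1-yl]oxy}diphenylsilane
Product: 9 3-(TBDPSO-methyl)but-3-enoic acid, via allylmagnesium chloride 8 (not isolated)
Conditions: Mg turnings, THF, 0 °C (slow addition); then CO2 (gas), −78 °C → rt; 1 M HCl work-up
Reagents that add atoms: carbon dioxide, O=C=O
Why: Carboxylation of an allylic Grignard reagent forms C7–C8; the 2-substituted allyl unit is symmetrical, so only one acid can form, and the β,γ-alkene should stay unconjugated under the acidic work-up.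

Step 7
Reactants: 9 3-(TBDPSO-methyl)but-3-enoic acid; 10 (4S)-4-benzyl-1,3-oxazolidin-2-one
Product: 12 (4S)-4-benzyl-3-[3-(TBDPSO-methyl)but-3-enoyl]-1,3-oxazolidin-2-one, via mixed pivalic anhydride 11 (not isolated)
Conditions: t-BuCOCl, Et3N, THF, −20 °C; then LiCl, 10, −20 → 0 °C
Reagents that add atoms: none
Why: N-acylation of the oxazolidinone through the mixed pivalic anhydride (LiCl/Et3N protocol); the low temperature should keep the β,γ-alkene from moving into conjugation.

Step 8
Reactants: 13 but-2-yn-1-ol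
Product: 15 (2Z)-3-iodobut-2-en-1-ol, via cyclic alkenylalanate 14 (not isolated)
Conditions: NaAlH2(OCH2CH2OMe)2, THF, 0 °C → rt; EtOAc; then I2, THF, −78 → 0 °C
Reagents that add atoms: iodine, II
Why: Alkoxide-directed trans-hydroalumination of a propargylic alcohol places aluminium on the distal carbon in a five-membered alanate; iodinolysis with retention gives the Z-iodoalkene that becomes C4=C5.

Step 9
Reactants: 15 (2Z)-3-iodobut-2-en-1-ol
Product: 16 (2Z)-3-iodobut-2-enal
Conditions: MnO2 (activated, excess), CH2Cl2, rt, dark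
Reagents that add atoms: none
Why: MnO2 oxidation of an allylic alcohol under neutral conditions should preserve the Z geometry; the enal is used without storage.

Step 10
Reactants: 12 (4S)-4-benzyl-3-[3-(TBDPSO-methyl)but-3-enoyl]-1,3-oxazolidin-2-one; 16 (2Z)-3-iodobut-2-enal
Product: 18 (4S)-4-benzyl-3-[(2S,3S,4Z)-3-hydroxy-5-iodo-2-(3-TBDPSO-prop-1-en-2-yl)hex-4-enoyl]-1,3-oxazolidin-2-one, via Z-boron enolate 17 (not isolated)
Conditions: n-Bu2BOTf, i-Pr2NEt, CH2Cl2, −78 → 0 °C; then 16, −78 → −10 °C; pH 7 buffer, MeOH, 30% H2O2, 0 °C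
Reagents that add atoms: none
Why: Evans syn-aldol: the Z-boron enolate reacts at its α-carbon through a Zimmerman–Traxler chair, with the (S)-benzyl group shielding one face, to form C6–C7 and set both centres as in the target (descriptors are S,S here only because iodine raises the priority of C5).

Step 11
Reactants: 18 aldol imide
Product: 19 (2S,3S,4Z)-3-hydroxy-5-iodo-N-methoxy-N-methyl-2-(3-TBDPSO-prop-1-en-2-yl)hex-4-enamide
Conditions: MeNHOMe·HCl, AlMe3, CH2Cl2, −20 → 0 °C; aq. potassium sodium tartrate work-up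
Reagents that add atoms: N,O-dimethylhydroxylamine hydrochloride, CNOC.Cl
Why: Weinreb transamidation of an aldol imide with the aluminium amide, assisted by the free β-hydroxyl; auxiliary 10 is released for re-use.

Step 12
Reactants: 19 hydroxy Weinreb amide
Product: 20 (2S,3S,4Z)-3-(TBSO)-5-iodo-N-methoxy-N-methyl-2-(3-TBDPSO-prop-1-en-2-yl)hex-4-enamide
Conditions: t-BuMe2SiOTf, 2,6-lutidine, CH2Cl2, −78 → 0 °C
Reagents that add atoms: tert-butyldimethylsilyl trifluoromethanesulfonate, CC(C)(C)[Si](C)(C)OS(=O)(=O)C(F)(F)F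
Why: Silyl triflate protection of a hindered secondary aldol hydroxyl; this group at C6 must outlast the C1 triethylsilyl ether.

Step 13
Reactants: 20 silyl-protected Weinreb amide
Product: 21 (3S,4S,5Z)-4-(TBSO)-6-iodo-3-(3-TBDPSO-prop-1-en-2-yl)hept-5-en-2-one
Conditions: MeMgBr, THF, 0 °C; aq. NH4Cl at 0 °C
Reagents that add atoms: methylmagnesium bromide, C[Mg]Br
Why: Weinreb ketone synthesis brings in C9; the chelated tetrahedral intermediate prevents over-addition and keeps C7 from enolising until the cold quench.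

Step 14
Reactants: 21 methyl ketone
Product: 23 (3S,4S,5Z)-2,4-bis(TBSO)-6-iodo-3-(3-TBDPSO-prop-1-en-2-yl)hepta-1,5-diene, via lithium enolate 22 (not isolated)
Conditions: LiN(i-Pr)2 (1.1 equiv), THF, −78 °C; then t-BuMe2SiOTf, −78 °C; Et3N-buffered work-up
Reagents that add atoms: tert-butyldimethylsilyl trifluoromethanesulfonate, CC(C)(C)[Si](C)(C)OS(=O)(=O)C(F)(F)F
Why: Kinetic deprotonation of the methyl group by the hindered amide (the C7 methine is more acidic but shielded) and O-silylation fix C9 as the future nucleophilic carbon while only one ketone is present.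

Step 15
Reactants: 23 iodo diene silyl enol ether; 4 (3S)-4-oxo-3-(TESO)pentanal
Product: 24 (3S,5S,6Z,8R,9S)-8,10-bis(TBSO)-5-hydroxy-6-methyl-3-(TESO)-9-(3-TBDPSO-prop-1-en-2-yl)undeca-6,10-dien-2-one
Conditions: CrCl2 (5 equiv), NiCl2 (2 mol%), degassed DMSO, rt
Reagents that add atoms: none
Why: Nozaki–Hiyama–Kishi coupling: nickel activates the C–I bond, the alkenyl group passes to chromium with retention of the Z geometry and adds to the aldehyde only, leaving ketone, enol ether and silyl ethers alone. The new C3 centre should follow the 1,3-anti preference of a β-silyloxy aldehyde; the bias is expected to be modest and the epimers are to be separated.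

Step 16
Reactants: 24 C3 alcohol
Product: 25 (3S,5S,6Z,8R,9S)-8,10-bis(TBSO)-6-methyl-2-oxo-3-(TESO)-9-(3-TBDPSO-prop-1-en-2-yl)undeca-6,10-dien-5-yl benzoate
Conditions: PhCOCl, pyridine, DMAP (cat.), CH2Cl2, 0 °C → rt
Reagents that add atoms: benzoyl chloride, O=C(Cl)c1ccccc1
Why: DMAP-catalysed acylation of the secondary allylic alcohol installs the C3 benzoate of the target, which then serves as the protecting group and drains the hemiketal equilibrium.

Step 17
Reactants: 25 benzoate silyl enol ether
Product: 26 (3S,5S,6Z,8R,9S)-11-bromo-8-(TBSO)-6-methyl-2,10-dioxo-3-(TESO)-9-(3-TBDPSO-prop-1-en-2-yl)undec-6-en-5-yl benzoate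
Conditions: N-bromosuccinimide, NaHCO3, THF, −78 °C
Reagents that add atoms: N-bromosuccinimide, O=C1CCC(=O)N1Br
Why: Electrophilic bromination of a silyl enol ether gives the α-bromo ketone at C9 only; the non-enolised C10 ketone and the less electron-rich alkenes should not react at −78 °C. The product is used at once.

Step 18
Reactants: 26 open-chain bromomethyl ketone
Product: 28 (1S,3S,4Z,6R,7S,10R)-3-benzoyloxy-6-(TBSO)-12-(TBDPSO)-10-hydroxy-1-(TESO)germacra-4,11(13)-dien-8-one, via samarium enolate 27 (not isolated)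
Conditions: SmI2 (2.2 equiv, 0.1 M in THF) added over 2 h to 26 (0.002 M in THF), −78 °C; aq. NH4Cl at −78 °C
Reagents that add atoms: none
Why: Two equivalents of SmI2 reduce the C9–Br bond by successive electron transfers to the trivalent-samarium enolate 27, formed at C9 only and not toward the epimerisable C7. The enolate adds to the C10 ketone with samarium bound to both oxygens, forming C9–C10 and a samarium aldolate that should not revert at −78 °C. The closest known reaction type is the SmI2-promoted intramolecular Reformatsky (samarium aldol) cyclisation of α-bromo carbonyl compounds to eight- to fourteen-membered β-hydroxy carbonyl rings; a ketone acceptor at ring size ten lies at the edge of that scope. The ten-membered carbocycle closes in a 10-(enolendo)-exo-trig mode. The new stereocentre C10 is controlled by C1 in the Felkin–Anh sense: the non-chelating silyloxy group lies anti to the incoming C9 and attack passes C1–H, which gives 10R from 1S, the relationship later needed for the trans-epoxide. The step needs C–Br reduction in preference to the α-silyloxy ketone and the benzoate, secured by the much faster reduction of α-bromo ketones and by adding the reductant to the substrate so that no excess is present. It also needs cyclisation in preference to oligomerisation, secured by dilution and by the Z-alkene and the substituents at C1, C3, C6 and C7, which bend the chain.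

Step 19
Reactants: 28 ten-membered β-hydroxy ketone
Product: 29 (1S,3S,4Z,6R,7R,8R,10R)-3-benzoyloxy-6-(TBSO)-12-(TBDPSO)-1-(TESO)germacra-4,11(13)-diene-8,10-diol
Conditions: Me4NBH(OAc)3, MeCN/AcOH (1:1), −30 → −20 °C
Reagents that add atoms: none
Why: Evans–Saksena reduction: the C10 hydroxyl exchanges onto boron and hydride is delivered intramolecularly through a six-membered chair, which should give the 1,3-anti diol, that is 8R; the acidic medium should not enolise C7.

Step 20
Reactants: 30 (2Z)-2-methylbut-2-enoic acid (angelic acid)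
Product: 31 (2Z)-2-methylbut-2-en-1-ol
Conditions: LiAlH4, Et2O, 0 °C
Reagents that add atoms: none
Why: Hydride reduction of an α,β-unsaturated acid to the allylic alcohol by 1,2-addition, with the Z geometry retained.

Step 21
Reactants: 31 (2Z)-2-methylbut-2-en-1-ol
Product: 32 [(2R,3S)-2,3-dimethyloxiran-2-yl]methanol
Conditions: Ti(Oi-Pr)4 (10 mol%), D-(−)-diethyl tartrate (12 mol%), t-BuOOH, 4 Å molecular sieves, CH2Cl2, −20 °C
Reagents that add atoms: tert-butyl hydroperoxide, CC(C)(C)OO
Why: Sharpless asymmetric epoxidation; the D-(−)-tartrate complex should deliver oxygen to the face that gives the (2R,3S) epoxy alcohol, and the cis relation of the C3 methyl and the CH2OH group follows from the Z-alkene.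

Step 22
Reactants: 32 [(2R,3S)-2,3-dimethyloxiran-2-yl]methanol
Product: 33 (2S,3S)-2,3-dimethyloxirane-2-carboxylic acid
Conditions: RuCl3·xH2O (2 mol%), NaIO4, MeCN/CCl4/H2O, rt
Reagents that add atoms: water, O
Why: Ruthenium-catalysed periodate oxidation of a primary epoxy alcohol to the glycidic acid (via the aldehyde hydrate) without opening the epoxide; the descriptor at C2 changes only through priorities.

Step 23
Reactants: 29 anti-diol; 33 (2S,3S)-2,3-dimethyloxirane-2-carboxylic acid
Product: 35 (1S,3S,4Z,6R,7R,8R,10R)-3-benzoyloxy-8-[(2S,3S)-2,3-dimethyloxirane-2-carbonyloxy]-6-(TBSO)-12-(TBDPSO)-1-(TESO)germacra-4,11(13)-dien-10-ol, via Yamaguchi mixed anhydride 34 (not isolated)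
Conditions: 33, 2,4,6-trichlorobenzoyl chloride, Et3N, THF, rt; then 29, DMAP, toluene, rt → 40 °C
Reagents that add atoms: none
Why: Yamaguchi esterification acylates the secondary C8 hydroxyl; the tertiary C10 hydroxyl should not react, so no protection is needed.

Step 24
Reactants: 35 fully protected ester
Product: 36 (1S,3S,4Z,6R,7R,8R,10R)-3-benzoyloxy-8-[(2S,3S)-2,3-dimethyloxirane-2-carbonyloxy]-6-(TBSO)-12-(TBDPSO)germacra-4,11(13)-diene-1,10-diol
Conditions: HF·pyridine, pyridine, THF, 0 °C
Reagents that add atoms: none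
Why: Selective cleavage of the most labile silyl ether (triethylsilyl) with buffered fluoride; the other two silyl ethers should survive the short exposure.

Step 25
Reactants: 36 1,10-diol
Product: 38 (1R,3S,4Z,6R,7R,8R,10R)-3-benzoyloxy-8-[(2S,3S)-2,3-dimethyloxirane-2-carbonyloxy]-1,10-epoxy-6-(TBSO)-12-(TBDPSO)germacra-4,11(13)-diene, via C1 mesylate 37 (not isolated)
Conditions: MeSO2Cl, Et3N, CH2Cl2, −20 → 0 °C; then DBU, 0 °C → rt
Reagents that add atoms: none
Why: The only secondary hydroxyl is mesylated and the C10 alkoxide displaces it in an intramolecular Williamson (3-exo-tet) SN2 reaction, inverting C1 to R and giving the trans-epoxide; the non-nucleophilic base should leave both esters alone.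

Step 26
Reactants: 38 silyl-protected epoxide
Product: 39 (1R,3S,4Z,6R,7S,8R,10R)-3-benzoyloxy-8-[(2S,3S)-2,3-dimethyloxirane-2-carbonyloxy]-1,10-epoxygermacra-4,11(13)-diene-6,12-diol
Conditions: HF·pyridine (excess), pyridine, THF, 0 °C → rt
Reagents that add atoms: none
Why: Fluoride desilylation of the secondary and the primary silyl ether; the pyridine buffer is meant to spare the trisubstituted epoxide and to avoid base-induced acyl migration.

Step 27
Reactants: 39 epoxy diol
Product: 40 (1R,3S,4Z,6R,7R,8R,10R)-3-benzoyloxy-8-[(2S,3S)-2,3-dimethyloxirane-2-carbonyloxy]-1,10-epoxygermacra-4,11(13)-dien-12,6-olide (CNP0324463.3)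
Conditions: TEMPO (20 mol%), PhI(OAc)2 (2.5 equiv), CH2Cl2, rt
Reagents that add atoms: none
Why: Oxoammonium-mediated oxidation selective for the primary allylic alcohol; the C12 aldehyde is trapped by the C6 hydroxyl as a lactol and oxidised further to the γ-lactone (oxidative lactonisation), whose trans fusion is already fixed by C6 and C7.

## Compound list

1 | (3S)-3-hydroxyoxolan-2-one [(S)-α-hydroxy-γ-butyrolactone] | O[C@H]1CCOC1=O | starting material
2 | (3S)-3-[(triethylsilyl)oxy]oxolan-2-one | CC[Si](CC)(CC)O[C@H]1CCOC1=O | intermediate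
3 | (3S)-5-hydroxy-3-[(triethylsilyl)oxy]pentan-2-one | CC(=O)[C@@H](O[Si](CC)(CC)CC)CCO | intermediate
4 | (3S)-4-oxo-3-[(triethylsilyl)oxy]pentanal | CC(=O)[C@@H](O[Si](CC)(CC)CC)CC=O | intermediate
5 | 2-methylidenepropane-1,3-diol | C=C(CO)CO | starting material
6 | 2-({[tert-butyl(diphenyl)silyl]oxy}methyl)prop-2-en-1-ol | C=C(CO)CO[Si](c1ccccc1)(c1ccccc1)C(C)(C)C | intermediate
7 | tert-butyl{[2-(chloromethyl)prop-2-en-1-yl]oxy}diphenylsilane | C=C(CCl)CO[Si](c1ccccc1)(c1ccccc1)C(C)(C)C | intermediate
8 | [2-({[tert-butyl(diphenyl)silyl]oxy}methyl)prop-2-en-1-yl]magnesium chloride (not isolated) | C=C(C[Mg]Cl)CO[Si](c1ccccc1)(c1ccccc1)C(C)(C)C | intermediate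
9 | 3-({[tert-butyl(diphenyl)silyl]oxy}methyl)but-3-enoic acid | C=C(CC(=O)O)CO[Si](c1ccccc1)(c1ccccc1)C(C)(C)C | intermediate
10 | (4S)-4-benzyl-1,3-oxazolidin-2-one | O=C1OC[C@H](Cc2ccccc2)N1 | starting material
11 | 3-({[tert-butyl(diphenyl)silyl]oxy}methyl)but-3-enoic pivalic anhydride (not isolated) | C=C(CC(=O)OC(=O)C(C)(C)C)CO[Si](c1ccccc1)(c1ccccc1)C(C)(C)C | intermediate
12 | (4S)-4-benzyl-3-[3-({[tert-butyl(diphenyl)silyl]oxy}methyl)but-3-enoyl]-1,3-oxazolidin-2-one | C=C(CC(=O)N1[C@@H](Cc2ccccc2)COC1=O)CO[Si](c1ccccc1)(c1ccccc1)C(C)(C)C | intermediate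
13 | but-2-yn-1-ol | CC#CCO | starting material
14 | sodium 2,2-bis(2-methoxyethoxy)-3-methyl-2,5-dihydro-1,2-oxaluminol-2-uide, the cyclic alkenylalanate (not isolated) | CC1=CCO[Al-]1(OCCOC)OCCOC.[Na+] | intermediate
15 | (2Z)-3-iodobut-2-en-1-ol | C/C(I)=C/CO | intermediate
16 | (2Z)-3-iodobut-2-enal | C/C(I)=C/C=O | intermediate
17 | (Z)-di-n-butylboron enolate of 12 (not isolated) | C=C(CO[Si](c1ccccc1)(c1ccccc1)C(C)(C)C)/C=C(\OB(CCCC)CCCC)N1[C@@H](Cc2ccccc2)COC1=O | intermediate
18 | (4S)-4-benzyl-3-[(2S,3S,4Z)-2-(3-{[tert-butyl(diphenyl)silyl]oxy}prop-1-en-2-yl)-3-hydroxy-5-iodohex-4-enoyl]-1,3-oxazolidin-2-one | C/C(I)=C/[C@@H](O)[C@H](C(=C)CO[Si](c1ccccc1)(c1ccccc1)C(C)(C)C)C(=O)N1[C@@H](Cc2ccccc2)COC1=O | intermediate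
19 | (2S,3S,4Z)-2-(3-{[tert-butyl(diphenyl)silyl]oxy}prop-1-en-2-yl)-3-hydroxy-5-iodo-N-methoxy-N-methylhex-4-enamide | C/C(I)=C/[C@@H](O)[C@H](C(=C)CO[Si](c1ccccc1)(c1ccccc1)C(C)(C)C)C(=O)N(C)OC | intermediate
20 | (2S,3S,4Z)-3-{[tert-butyl(dimethyl)silyl]oxy}-2-(3-{[tert-butyl(diphenyl)silyl]oxy}prop-1-en-2-yl)-5-iodo-N-methoxy-N-methylhex-4-enamide | C/C(I)=C/[C@@H](O[Si](C)(C)C(C)(C)C)[C@H](C(=C)CO[Si](c1ccccc1)(c1ccccc1)C(C)(C)C)C(=O)N(C)OC | intermediate
21 | (3S,4S,5Z)-4-{[tert-butyl(dimethyl)silyl]oxy}-3-(3-{[tert-butyl(diphenyl)silyl]oxy}prop-1-en-2-yl)-6-iodohept-5-en-2-one | C/C(I)=C/[C@@H](O[Si](C)(C)C(C)(C)C)[C@H](C(=C)CO[Si](c1ccccc1)(c1ccccc1)C(C)(C)C)C(C)=O | intermediate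
22 | lithium enolate of 21 at C9 (not isolated) | C/C(I)=C/[C@@H](O[Si](C)(C)C(C)(C)C)[C@H](C(=C)CO[Si](c1ccccc1)(c1ccccc1)C(C)(C)C)C(=C)O[Li] | intermediate
23 | (3S,4S,5Z)-2,4-bis{[tert-butyl(dimethyl)silyl]oxy}-3-(3-{[tert-butyl(diphenyl)silyl]oxy}prop-1-en-2-yl)-6-iodohepta-1,5-diene | C/C(I)=C/[C@@H](O[Si](C)(C)C(C)(C)C)[C@H](C(=C)CO[Si](c1ccccc1)(c1ccccc1)C(C)(C)C)C(=C)O[Si](C)(C)C(C)(C)C | intermediate
24 | (3S,5S,6Z,8R,9S)-8,10-bis{[tert-butyl(dimethyl)silyl]oxy}-9-(3-{[tert-butyl(diphenyl)silyl]oxy}prop-1-en-2-yl)-5-hydroxy-6-methyl-3-[(triethylsilyl)oxy]undeca-6,10-dien-2-one | CC(=O)[C@@H](O[Si](CC)(CC)CC)C[C@H](O)/C(C)=C\[C@@H](O[Si](C)(C)C(C)(C)C)[C@H](C(=C)CO[Si](c1ccccc1)(c1ccccc1)C(C)(C)C)C(=C)O[Si](C)(C)C(C)(C)C | intermediate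
25 | (3S,5S,6Z,8R,9S)-8,10-bis{[tert-butyl(dimethyl)silyl]oxy}-9-(3-{[tert-butyl(diphenyl)silyl]oxy}prop-1-en-2-yl)-6-methyl-2-oxo-3-[(triethylsilyl)oxy]undeca-6,10-dien-5-yl benzoate | CC(=O)[C@@H](O[Si](CC)(CC)CC)C[C@H](OC(=O)c1ccccc1)/C(C)=C\[C@@H](O[Si](C)(C)C(C)(C)C)[C@H](C(=C)CO[Si](c1ccccc1)(c1ccccc1)C(C)(C)C)C(=C)O[Si](C)(C)C(C)(C)C | intermediate
26 | (3S,5S,6Z,8R,9S)-11-bromo-8-{[tert-butyl(dimethyl)silyl]oxy}-9-(3-{[tert-butyl(diphenyl)silyl]oxy}prop-1-en-2-yl)-6-methyl-2,10-dioxo-3-[(triethylsilyl)oxy]undec-6-en-5-yl benzoate | CC(=O)[C@@H](O[Si](CC)(CC)CC)C[C@H](OC(=O)c1ccccc1)/C(C)=C\[C@@H](O[Si](C)(C)C(C)(C)C)[C@H](C(=C)CO[Si](c1ccccc1)(c1ccccc1)C(C)(C)C)C(=O)CBr | intermediate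
27 | diiodosamarium enolate of 26 at C8–C9 (not isolated) | CC(=O)[C@@H](O[Si](CC)(CC)CC)C[C@H](OC(=O)c1ccccc1)/C(C)=C\[C@@H](O[Si](C)(C)C(C)(C)C)[C@H](C(=C)CO[Si](c1ccccc1)(c1ccccc1)C(C)(C)C)C(=C)O[Sm](I)I | intermediate
28 | (1S,3S,4Z,6R,7S,10R)-3-benzoyloxy-6-(tert-butyldimethylsilyloxy)-12-(tert-butyldiphenylsilyloxy)-10-hydroxy-1-(triethylsilyloxy)germacra-4,11(13)-dien-8-one | C[C@]1(O)[C@@H](O[Si](CC)(CC)CC)C[C@H](OC(=O)c2ccccc2)/C(C)=C\[C@@H](O[Si](C)(C)C(C)(C)C)[C@H](C(=C)CO[Si](c2ccccc2)(c2ccccc2)C(C)(C)C)C(=O)C1 | intermediate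
29 | (1S,3S,4Z,6R,7R,8R,10R)-3-benzoyloxy-6-(tert-butyldimethylsilyloxy)-12-(tert-butyldiphenylsilyloxy)-1-(triethylsilyloxy)germacra-4,11(13)-diene-8,10-diol | C[C@]1(O)[C@@H](O[Si](CC)(CC)CC)C[C@H](OC(=O)c2ccccc2)/C(C)=C\[C@@H](O[Si](C)(C)C(C)(C)C)[C@H](C(=C)CO[Si](c2ccccc2)(c2ccccc2)C(C)(C)C)[C@H](O)C1 | intermediate
30 | (2Z)-2-methylbut-2-enoic acid (angelic acid) | C/C=C(/C)C(=O)O | starting material
31 | (2Z)-2-methylbut-2-en-1-ol | C/C=C(/C)CO | intermediate
32 | [(2R,3S)-2,3-dimethyloxiran-2-yl]methanol | OC[C@@]1(C)O[C@H]1C | intermediate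
33 | (2S,3S)-2,3-dimethyloxirane-2-carboxylic acid | OC(=O)[C@@]1(C)O[C@H]1C | intermediate
34 | (2S,3S)-2,3-dimethyloxirane-2-carboxylic 2,4,6-trichlorobenzoic anhydride (not isolated) | O=C(OC(=O)[C@@]1(C)O[C@H]1C)c1c(Cl)cc(Cl)cc1Cl | intermediate
35 | (1S,3S,4Z,6R,7R,8R,10R)-3-benzoyloxy-8-[(2S,3S)-2,3-dimethyloxirane-2-carbonyloxy]-6-(tert-butyldimethylsilyloxy)-12-(tert-butyldiphenylsilyloxy)-1-(triethylsilyloxy)germacra-4,11(13)-dien-10-ol | C[C@]1(O)[C@@H](O[Si](CC)(CC)CC)C[C@H](OC(=O)c2ccccc2)/C(C)=C\[C@@H](O[Si](C)(C)C(C)(C)C)[C@H](C(=C)CO[Si](c2ccccc2)(c2ccccc2)C(C)(C)C)[C@H](OC(=O)[C@@]2(C)O[C@H]2C)C1 | intermediate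
36 | (1S,3S,4Z,6R,7R,8R,10R)-3-benzoyloxy-8-[(2S,3S)-2,3-dimethyloxirane-2-carbonyloxy]-6-(tert-butyldimethylsilyloxy)-12-(tert-butyldiphenylsilyloxy)germacra-4,11(13)-diene-1,10-diol | C[C@]1(O)[C@@H](O)C[C@H](OC(=O)c2ccccc2)/C(C)=C\[C@@H](O[Si](C)(C)C(C)(C)C)[C@H](C(=C)CO[Si](c2ccccc2)(c2ccccc2)C(C)(C)C)[C@H](OC(=O)[C@@]2(C)O[C@H]2C)C1 | intermediate
37 | 1-O-methanesulfonate of 36 (not isolated) | C[C@]1(O)[C@@H](OS(C)(=O)=O)C[C@H](OC(=O)c2ccccc2)/C(C)=C\[C@@H](O[Si](C)(C)C(C)(C)C)[C@H](C(=C)CO[Si](c2ccccc2)(c2ccccc2)C(C)(C)C)[C@H](OC(=O)[C@@]2(C)O[C@H]2C)C1 | intermediate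
38 | (1R,3S,4Z,6R,7R,8R,10R)-3-benzoyloxy-8-[(2S,3S)-2,3-dimethyloxirane-2-carbonyloxy]-1,10-epoxy-6-(tert-butyldimethylsilyloxy)-12-(tert-butyldiphenylsilyloxy)germacra-4,11(13)-diene | C[C@]12O[C@@H]1C[C@H](OC(=O)c3ccccc3)/C(C)=C\[C@@H](O[Si](C)(C)C(C)(C)C)[C@H](C(=C)CO[Si](c3ccccc3)(c3ccccc3)C(C)(C)C)[C@H](OC(=O)[C@@]3(C)O[C@H]3C)C2 | intermediate
39 | (1R,3S,4Z,6R,7S,8R,10R)-3-benzoyloxy-8-[(2S,3S)-2,3-dimethyloxirane-2-carbonyloxy]-1,10-epoxygermacra-4,11(13)-diene-6,12-diol | C[C@]12O[C@@H]1C[C@H](OC(=O)c3ccccc3)/C(C)=C\[C@@H](O)[C@H](C(=C)CO)[C@H](OC(=O)[C@@]3(C)O[C@H]3C)C2 | intermediate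
40 | (1R,3S,4Z,6R,7R,8R,10R)-3-benzoyloxy-8-[(2S,3S)-2,3-dimethyloxirane-2-carbonyloxy]-1,10-epoxygermacra-4,11(13)-dien-12,6-olide (CNP0324463.3) | C=C1C(=O)O[C@@H]2/C=C(/C)[C@@H](OC(=O)c3ccccc3)C[C@H]3O[C@]3(C)C[C@@H](OC(=O)[C@@]3(C)O[C@H]3C)[C@@H]12 | target

## Step count and least certain steps

Total: 27 steps. Longest linear sequence: 19 steps (from 5: steps 4–7, 10–19, 23–27).

**Step 18 (key step).** The ring may fail to close. The samarium enolate can be protonated or react intermolecularly, and a ketone acceptor in a ten-membered transition state is slow. Excess reductant could also attack the α-silyloxy ketone, and chelation of samarium by the C1 oxygen would erode the Felkin–Anh preference. Fallback, from 23 and 3 back to 28: the two ring bonds are made in the opposite order. Silyl enol ether 23 is brominated with N-bromosuccinimide to the bromomethyl ketone F1, and hydroxy ketone 3 is protected with 4-methoxybenzyl trichloroacetimidate (camphorsulfonic acid cat.) as ether F2. An intermolecular SmI2 Reformatsky addition of F1 to F2 forms C9–C10 under the same Felkin–Anh control and gives the tertiary aldol F3. DDQ then frees the primary alcohol F4 and Dess–Martin oxidation gives the aldehyde F5. An intramolecular Nozaki–Hiyama–Kishi reaction (CrCl2, cat. NiCl2, DMSO, high dilution) closes the ring at C3–C4 to the macrocyclic alcohol F6, which is benzoylated to 28.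

**Step 15.** Facial selectivity at C3 is likely to be poor, because 1,3-induction from a β-silyloxy group is weak in chromium-mediated additions; the chromium salts may also hydrolyse some of the enol ether. Fallback, from 23 and 4 back to 25: the unwanted (5R)-alcohol F7 is not discarded but treated with benzoic acid, PPh3 and diisopropyl azodicarboxylate. The Mitsunobu reaction inverts C3 and installs the benzoate in one operation, so both epimers converge on 25.

**Step 19.** Hydride may be delivered to the wrong face if the ring conformation overrides the six-membered chair, or ligand exchange at the tertiary hydroxyl may be too slow for intramolecular delivery. Fallback, from 28 back to 29: the 8-epimeric diol F8 is inverted at C8 by a Mitsunobu reaction with chloroacetic acid to give the (8R)-chloroacetate F9. The chloroacetate is then cleaved with thiourea/NaHCO3, which leaves the benzoate untouched, to give 29.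

**Step 25.** The mesylate may undergo base-induced elimination toward C2, or the C10 alkoxide may transfer the C8 acyl group, in competition with ring closure. Fallback, from 36 back to 38: cyclodehydration of diol 36 under Mitsunobu conditions (PPh3, diisopropyl azodicarboxylate), which activates the secondary C1 hydroxyl and closes the epoxide with the same inversion, without sulfonate or amidine base.

**Step 26.** The 1,10-epoxide may open, by fluoride or by transannular attack of C4=C5, during the long acidic exposure needed to remove the secondary and the diphenylsilyl ethers. Fallback, from 35 back to 40: the order of the last operations is changed so that the epoxide is never exposed to HF. Ester 35 is desilylated completely (HF·pyridine) to the tetraol F10. Aerobic oxidative lactonisation with Cu(MeCN)4OTf, 2,2'-bipyridine, TEMPO and N-methylimidazole in MeCN gives the lactone diol F11; this oxidant is chosen because PhI(OAc)2 could cleave the 1,10-glycol. Mesylation gives the C1 mesylate F12, and DBU closes the epoxide to 40.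

## Further compounds

F1 | step 18 | (3S,4S,5Z)-1-bromo-4-{[tert-butyl(dimethyl)silyl]oxy}-3-(3-{[tert-butyl(diphenyl)silyl]oxy}prop-1-en-2-yl)-6-iodohept-5-en-2-one | C/C(I)=C/[C@@H](O[Si](C)(C)C(C)(C)C)[C@H](C(=C)CO[Si](c1ccccc1)(c1ccccc1)C(C)(C)C)C(=O)CBr
F2 | step 18 | (3S)-5-[(4-methoxybenzyl)oxy]-3-[(triethylsilyl)oxy]pentan-2-one | CC(=O)[C@@H](O[Si](CC)(CC)CC)CCOCc1ccc(OC)cc1
F3 | step 18 | (1S,4Z,6S,7S,10R)-6-(tert-butyldimethylsilyloxy)-12-(tert-butyldiphenylsilyloxy)-10-hydroxy-4-iodo-3-(4-methoxybenzyloxy)-1-(triethylsilyloxy)-3,4-secogermacra-4,11(13)-dien-8-one | C[C@@](O)(CC(=O)[C@@H](C(=C)CO[Si](c1ccccc1)(c1ccccc1)C(C)(C)C)[C@H](O[Si](C)(C)C(C)(C)C)/C=C(/C)I)[C@@H](O[Si](CC)(CC)CC)CCOCc1ccc(OC)cc1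
F4 | step 18 | (1S,4Z,6S,7S,10R)-6-(tert-butyldimethylsilyloxy)-12-(tert-butyldiphenylsilyloxy)-3,10-dihydroxy-4-iodo-1-(triethylsilyloxy)-3,4-secogermacra-4,11(13)-dien-8-one | C[C@@](O)(CC(=O)[C@@H](C(=C)CO[Si](c1ccccc1)(c1ccccc1)C(C)(C)C)[C@H](O[Si](C)(C)C(C)(C)C)/C=C(/C)I)[C@@H](O[Si](CC)(CC)CC)CCO
F5 | step 18 | (1S,4Z,6S,7S,10R)-6-(tert-butyldimethylsilyloxy)-12-(tert-butyldiphenylsilyloxy)-10-hydroxy-4-iodo-8-oxo-1-(triethylsilyloxy)-3,4-secogermacra-4,11(13)-dien-3-al | C[C@@](O)(CC(=O)[C@@H](C(=C)CO[Si](c1ccccc1)(c1ccccc1)C(C)(C)C)[C@H](O[Si](C)(C)C(C)(C)C)/C=C(/C)I)[C@@H](O[Si](CC)(CC)CC)CC=O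
F6 | step 18 | (1S,3S,4Z,6R,7S,10R)-6-(tert-butyldimethylsilyloxy)-12-(tert-butyldiphenylsilyloxy)-3,10-dihydroxy-1-(triethylsilyloxy)germacra-4,11(13)-dien-8-one | C[C@]1(O)[C@@H](O[Si](CC)(CC)CC)C[C@H](O)/C(C)=C\[C@@H](O[Si](C)(C)C(C)(C)C)[C@H](C(=C)CO[Si](c2ccccc2)(c2ccccc2)C(C)(C)C)C(=O)C1
F7 | step 15 | (3S,5R,6Z,8R,9S)-8,10-bis{[tert-butyl(dimethyl)silyl]oxy}-9-(3-{[tert-butyl(diphenyl)silyl]oxy}prop-1-en-2-yl)-5-hydroxy-6-methyl-3-[(triethylsilyl)oxy]undeca-6,10-dien-2-one (5-epimer of 24) | CC(=O)[C@@H](O[Si](CC)(CC)CC)C[C@@H](O)/C(C)=C\[C@@H](O[Si](C)(C)C(C)(C)C)[C@H](C(=C)CO[Si](c1ccccc1)(c1ccccc1)C(C)(C)C)C(=C)O[Si](C)(C)C(C)(C)C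
F8 | step 19 | (1S,3S,4Z,6R,7R,8S,10R)-3-benzoyloxy-6-(tert-butyldimethylsilyloxy)-12-(tert-butyldiphenylsilyloxy)-1-(triethylsilyloxy)germacra-4,11(13)-diene-8,10-diol (8-epimer of 29) | C[C@]1(O)[C@@H](O[Si](CC)(CC)CC)C[C@H](OC(=O)c2ccccc2)/C(C)=C\[C@@H](O[Si](C)(C)C(C)(C)C)[C@H](C(=C)CO[Si](c2ccccc2)(c2ccccc2)C(C)(C)C)[C@@H](O)C1
F9 | step 19 | (1S,3S,4Z,6R,7R,8R,10R)-3-benzoyloxy-8-(chloroacetoxy)-6-(tert-butyldimethylsilyloxy)-12-(tert-butyldiphenylsilyloxy)-1-(triethylsilyloxy)germacra-4,11(13)-dien-10-ol | C[C@]1(O)[C@@H](O[Si](CC)(CC)CC)C[C@H](OC(=O)c2ccccc2)/C(C)=C\[C@@H](O[Si](C)(C)C(C)(C)C)[C@H](C(=C)CO[Si](c2ccccc2)(c2ccccc2)C(C)(C)C)[C@H](OC(=O)CCl)C1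
F0 | step 25 | none | none
F10 | step 26 | (1S,3S,4Z,6R,7S,8R,10R)-3-benzoyloxy-8-[(2S,3S)-2,3-dimethyloxirane-2-carbonyloxy]germacra-4,11(13)-diene-1,6,10,12-tetrol | C[C@]1(O)[C@@H](O)C[C@H](OC(=O)c2ccccc2)/C(C)=C\[C@@H](O)[C@H](C(=C)CO)[C@H](OC(=O)[C@@]2(C)O[C@H]2C)C1
F11 | step 26 | (1S,3S,4Z,6R,7R,8R,10R)-3-benzoyloxy-8-[(2S,3S)-2,3-dimethyloxirane-2-carbonyloxy]-1,10-dihydroxygermacra-4,11(13)-dien-12,6-olide | C=C1C(=O)O[C@@H]2/C=C(/C)[C@@H](OC(=O)c3ccccc3)C[C@H](O)[C@](C)(O)C[C@@H](OC(=O)[C@@]3(C)O[C@H]3C)[C@@H]12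
F12 | step 26 | 1-O-methanesulfonate of F11 | C=C1C(=O)O[C@@H]2/C=C(/C)[C@@H](OC(=O)c3ccccc3)C[C@H](OS(C)(=O)=O)[C@](C)(O)C[C@@H](OC(=O)[C@@]3(C)O[C@H]3C)[C@@H]12
A1 | alternative 1 | methyl (3R,4R,6E,9S,10Z)-9-(tert-butyldimethylsilyloxy)-3-formyl-11-iodo-4-(4-methoxybenzyloxy)-6,10-dimethylundeca-6,10-dienoate, the open-chain Z-iodoalkene aldehyde ester | I/C=C(/C)[C@@H](O[Si](C)(C)C(C)(C)C)C/C=C(\C)C[C@@H](OCc1ccc(OC)cc1)[C@@H](CC(=O)OC)C=O
A2 | alternative 1 | (1(10)E,4Z)-3-(tert-butyldimethylsilyloxy)-8-(4-methoxybenzyloxy)-13-norgermacra-1(10),4-dien-12,6-olide, trans-fused | C1C(=O)O[C@@H]2/C=C(/C)[C@@H](O[Si](C)(C)C(C)(C)C)C/C=C(\C)C[C@@H](OCc3ccc(OC)cc3)[C@@H]12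
A3 | alternative 2 | (2Z,6E)-farnesyl diphosphate | CC(C)=CCC/C(C)=C/CC/C(C)=C\COP(=O)(O)OP(=O)(O)O
A4 | alternative 2 | (1(10)E,4Z)-germacra-1(10),4,11-triene (Z,E-germacrene A) | C=C(C)[C@H]1C/C=C(/C)CC/C=C(\C)CC1
A5 | alternative 3 | (2Z,6E)-8-[benzyl(dimethyl)silyl]-4-(tert-butyldimethylsilyloxy)-3,7-dimethylcyclodeca-2,6-dien-1-one | O=C1/C=C(/C)[C@@H](O[Si](C)(C)C(C)(C)C)C/C=C(\C)C[C@@H]([Si](C)(C)Cc2ccccc2)C1
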